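**Retrosynthetic overview**

- Target ⇐ Pinnick oxidation of the 7-O-methyl aldehyde ⇐ Mitsunobu O-methylation of a tricyclic lactol through its ring-opened form; prenyl ⇐ allyl by cross-metathesis.
- Tricyclic lactol ⇐ one-flask double annulation of an aryloxy acid with cinnamaldehyde: intramolecular Friedel–Crafts acylation (C4–C4a, pyranone ring), then iminium-catalysed Friedel–Crafts/hemiacetalisation (C8–CHPh and O7–C, second pyran ring).
- Aryloxy acid ⇐ Mitsunobu ether (O1–C2, inversion) between symmetrical 2-allylphloroglucinol and the anti-aldol ester from Fráter–Seebach methylation of methyl (R)-3-hydroxybutanoate.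
- Ring order: benzene ring bought; pyranone and lactol rings formed together in step 4; lactol ring opened again in step 6. C2/C3 come from the chiral pool, the benzylic centre from the catalyst; the C6 allyl group leaves C8 as the only free ring carbon.

Assumption: the SMILES is read literally, i.e. cis-(2S,3R)-2,3-dimethylchromanone and (R) at the benzylic carbon.

**Route**

Step 1
Reactants: 1 phloroglucinol; 2 allyl bromide
Product: 3 2-allylbenzene-1,3,5-triol (2-allylphloroglucinol)
Conditions: 1 (3 equiv), KOH (1 equiv), H2O, 0 °C to rt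
Reagents that add atoms: allyl bromide 2 (C=CCBr)
Why: C-alkylation of the ambident phloroglucinolate is favoured in water (SN2 on allyl bromide); excess 1 limits polyallylation and is washed out with water; no stereocenter is formed.

Step 2
Reactants: 4 methyl (3R)-3-hydroxybutanoate; 5 iodomethane
Product: 6 methyl (2R,3R)-3-hydroxy-2-methylbutanoate (2,3-anti)
Conditions: LDA (2.2 equiv), THF, −78 to −20 °C; then MeI, DMPU, −78 to 0 °C
Reagents that add atoms: iodomethane 5 (CI)
Why: Fráter–Seebach alkylation: the chelated lithium alkoxide–enolate dianion is methylated anti to the C3 methyl group, giving the 2,3-anti (2R,3R) ester (dr about 95:5) with C3 unchanged.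

Step 3
Reactants: 3 2-allylphloroglucinol; 6 methyl (2R,3R)-3-hydroxy-2-methylbutanoate
Product: 8 (2R,3S)-3-(4-allyl-3,5-dihydroxyphenoxy)-2-methylbutanoic acid, via methyl ester 7 (not isolated)
Conditions: PPh3, DIAD, 6 (1.2 equiv), THF, 0 °C to rt; then LiOH, H2O/MeOH, rt; HCl work-up (acid–base extraction)
Reagents that add atoms: lithium hydroxide ([Li+].[OH-])
Why: Mitsunobu etherification at the only phenol not flanked by the allyl group runs by SN2 with inversion at C3 (3R to 3S, C2 untouched); in-flask saponification (the phenoxide dianion is too poor a leaving group for E1cB) lets the acid be extracted away from Ph3PO and the hydrazide.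

Step 4
Reactants: 8 (2R,3S)-3-(4-allyl-3,5-dihydroxyphenoxy)-2-methylbutanoic acid; 9 (E)-cinnamaldehyde
Product: 12 (2S,3R,10R)-6-allyl-5,8-dihydroxy-2,3-dimethyl-10-phenyl-2,3,9,10-tetrahydro-4H,8H-pyrano[2,3-f]chromen-4-one (tricyclic lactol; C8 epimers), via chromanone 10 (not isolated), via open-chain aldehyde 11 (not isolated)
Conditions: TFAA (2 equiv), CH2Cl2, 0 °C, 1 h; MeOH quench, evaporate; then 9 (1.5 equiv), (R)-α,α-diphenylprolinol TMS ether (20 mol%), PhCO2H (20 mol%), toluene, 0 °C to rt
Reagents that add atoms: (E)-cinnamaldehyde 9 (O=C/C=C/c1ccccc1)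
Why: Proposed new method: TFAA turns the acid into a mixed anhydride that acylates the ring ortho to the ether oxygen (both ortho carbons are equivalent) in a stereoretentive intramolecular Friedel–Crafts acylation (known for 3-aryloxypropanoic acids to chroman-4-ones), and the resulting vinylogous acid 10, whose only free ring carbon is C8, then adds to the cinnamaldehyde iminium ion of the (R)-catalyst on the face opposite the CPh2OTMS group, setting the (R)-benzylic centre before the 7-OH closes the hemiacetal; the closest precedent is the diarylprolinol-silyl-ether Michael/hemiacetalisation of enals with 4-hydroxycoumarin, cyclic 1,3-diones and naphthols, and the telescoping relies on residual TFA serving as acid co-catalyst.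

Step 5
Reactants: 12 tricyclic allyl lactol; 13 2-methylbut-2-ene
Product: 14 (2S,3R,10R)-5,8-dihydroxy-2,3-dimethyl-6-(3-methylbut-2-en-1-yl)-10-phenyl-2,3,9,10-tetrahydro-4H,8H-pyrano[2,3-f]chromen-4-one (prenyl lactol; C8 epimers)
Conditions: Grubbs II (5 mol%), 2-methylbut-2-ene/CH2Cl2, 40 °C
Reagents that add atoms: 2-methylbut-2-ene 13 (CC=C(C)C)
Why: Olefin cross-metathesis of the terminal allyl group with 2-methylbut-2-ene (propene lost) gives the prenyl group under neutral conditions that leave the phenols, the lactol and all three stereocenters untouched.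

Step 6
Reactants: 14 prenyl lactol; 15 methanol
Product: 16 (3R)-3-[(2S,3R)-5-hydroxy-7-methoxy-2,3-dimethyl-6-(3-methylbut-2-en-1-yl)-4-oxochroman-8-yl]-3-phenylpropanal
Conditions: PPh3, DIAD, MeOH (3 equiv), THF, 0 °C to rt
Reagents that add atoms: methanol 15 (CO)
Why: Mitsunobu O-methylation: deprotonation of the lactol funnels into the ring-opened 7-phenoxide (para-acyl phenol, pKa about 8), which attacks MeO–PPh3+ and traps the aldehyde form; the chelated 5-OH is not alkylated and the neutral medium does not epimerise C3.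

Step 7
Reactants: 16 7-O-methyl aldehyde
Product: 17 (3R)-3-[(2S,3R)-5-hydroxy-7-methoxy-2,3-dimethyl-6-(3-methylbut-2-en-1-yl)-4-oxochroman-8-yl]-3-phenylpropanoic acid (CNP0172137.1)
Conditions: NaClO2, NaH2PO4, 2-methylbut-2-ene, t-BuOH/H2O, 0 °C to rt
Reagents that add atoms: sodium chlorite ([Na+].[O-]Cl=O)
Why: Pinnick oxidation takes the aldehyde to the acid at about pH 4 with 2-methylbut-2-ene scavenging HOCl, so the prenyl group, the fully substituted ring and the base-sensitive cis-2,3-dimethylchromanone are untouched.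

**Compound list**

1 | phloroglucinol (benzene-1,3,5-triol) | Oc1cc(O)cc(O)c1 | starting material
2 | allyl bromide (3-bromoprop-1-ene) | C=CCBr | starting material
3 | 2-allylbenzene-1,3,5-triol | C=CCc1c(O)cc(O)cc1O | intermediate
4 | methyl (3R)-3-hydroxybutanoate | C[C@@H](O)CC(=O)OC | starting material
5 | iodomethane | CI | starting material
6 | methyl (2R,3R)-3-hydroxy-2-methylbutanoate | C[C@@H](O)[C@@H](C)C(=O)OC | intermediate
7 | methyl (2R,3S)-3-(4-allyl-3,5-dihydroxyphenoxy)-2-methylbutanoate | C[C@H](Oc1cc(O)c(CC=C)c(O)c1)[C@@H](C)C(=O)OC | intermediate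
8 | (2R,3S)-3-(4-allyl-3,5-dihydroxyphenoxy)-2-methylbutanoic acid | C[C@H](Oc1cc(O)c(CC=C)c(O)c1)[C@@H](C)C(=O)O | intermediate
9 | (E)-cinnamaldehyde | O=C/C=C/c1ccccc1 | starting material
10 | (2S,3R)-6-allyl-5,7-dihydroxy-2,3-dimethylchroman-4-one (cis) | C=CCc1c(O)c2c(cc1O)O[C@@H](C)[C@@H](C)C2=O | intermediate
11 | (3R)-3-[(2S,3R)-6-allyl-5,7-dihydroxy-2,3-dimethyl-4-oxochroman-8-yl]-3-phenylpropanal | C=CCc1c(O)c2c(c([C@H](CC=O)c3ccccc3)c1O)O[C@@H](C)[C@@H](C)C2=O | intermediate
12 | (2S,3R,10R)-6-allyl-5,8-dihydroxy-2,3-dimethyl-10-phenyl-2,3,9,10-tetrahydro-4H,8H-pyrano[2,3-f]chromen-4-one (C8 epimers) | C=CCc1c(O)c2c(c3c1OC(O)C[C@@H]3c1ccccc1)O[C@@H](C)[C@@H](C)C2=O | intermediate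
13 | 2-methylbut-2-ene | CC=C(C)C | starting material
14 | (2S,3R,10R)-5,8-dihydroxy-2,3-dimethyl-6-(3-methylbut-2-en-1-yl)-10-phenyl-2,3,9,10-tetrahydro-4H,8H-pyrano[2,3-f]chromen-4-one (C8 epimers) | CC(C)=CCc1c(O)c2c(c3c1OC(O)C[C@@H]3c1ccccc1)O[C@@H](C)[C@@H](C)C2=O | intermediate
15 | methanol | CO | starting material
16 | (3R)-3-[(2S,3R)-5-hydroxy-7-methoxy-2,3-dimethyl-6-(3-methylbut-2-en-1-yl)-4-oxochroman-8-yl]-3-phenylpropanal | COc1c(CC=C(C)C)c(O)c2c(c1[C@H](CC=O)c1ccccc1)O[C@@H](C)[C@@H](C)C2=O | intermediate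
17 | (3R)-3-[(2S,3R)-5-hydroxy-7-methoxy-2,3-dimethyl-6-(3-methylbut-2-en-1-yl)-4-oxochroman-8-yl]-3-phenylpropanoic acid | COc1c(CC=C(C)C)c(O)c2c(c1[C@H](CC(=O)O)c1ccccc1)O[C@@H](C)[C@@H](C)C2=O | target

**Summary**

Total steps: 7. Longest linear sequence: 6 (steps 1, 3, 4, 5, 6, 7 from phloroglucinol; equally 2, 3, 4, 5, 6, 7 from 4).

Steps most likely to fail, in order of risk: step 4, step 3, step 6.

Step 3 (Mitsunobu ether). The β-hydroxy ester can eliminate to methyl tiglate, and the regioselectivity among the three phenols rests on sterics only. Fallback: the C–O bond is made by β-lactone opening instead. Setting out from 6, saponification (LiOH, H2O/THF) gives (2R,3R)-3-hydroxy-2-methylbutanoic acid F1. PhSO2Cl in pyridine at 0 °C closes it with retention at both centres to (3R,4R)-3,4-dimethyloxetan-2-one F2. The monosodium phenoxide of 3 (aqueous NaOH, rt) opens F2 at C4 by alkyl–oxygen cleavage with inversion and gives the acid 8 directly, where the route is rejoined.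

Step 4 (one-flask double annulation). Three things can go wrong: the acylium can lose the phenol and re-add through a tigloyl pathway (loss of the cis stereochemistry), the acylphloroglucinol may be too poor a nucleophile for the iminium ion, or the face selectivity may be low. Fallback: the rings are closed one at a time and the phenyl group is brought in by metal catalysis. Setting out from 8, the acylation is run alone and the chromanone 10 is isolated. Condensation of 10 with ethyl propiolate (ZnCl2, dioxane, 80 °C, Pechmann-type hydroarylation/lactonisation at C8/O7) gives the coumarin (2S,3R)-6-allyl-5-hydroxy-2,3-dimethyl-2,3-dihydro-4H,8H-pyrano[2,3-f]chromene-4,8-dione F3. Rh(acac)(C2H4)2/(R)-SEGPHOS-catalysed 1,4-addition of PhB(OH)2 (dioxane/H2O, 60 °C) gives (2S,3R,10R)-6-allyl-5-hydroxy-2,3-dimethyl-10-phenyl-2,3,9,10-tetrahydro-4H,8H-pyrano[2,3-f]chromene-4,8-dione F4; the (R) sense is assumed by analogy with 6-methylcoumarin. DIBAL-H (CH2Cl2, −78 °C) reduces the aryl lactone to the lactol, rejoining the route at 12.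

Step 6 (methylation of the lactol). The lactol may be activated at the anomeric OH and give acetals, or the open form may react too slowly. Fallback: go through the lactone and an ester. Setting out from 14, Fétizon oxidation (Ag2CO3/Celite, toluene, 80 °C) gives (2S,3R,10R)-5-hydroxy-2,3-dimethyl-6-(3-methylbut-2-en-1-yl)-10-phenyl-2,3,9,10-tetrahydro-4H,8H-pyrano[2,3-f]chromene-4,8-dione F5. Methanolysis with catalytic i-Pr2NEt in MeOH and in-flask trapping of the 7-OH with TMSCHN2 gives methyl (3R)-3-[(2S,3R)-5-hydroxy-7-methoxy-2,3-dimethyl-6-(3-methylbut-2-en-1-yl)-4-oxochroman-8-yl]-3-phenylpropanoate F6. Me3SnOH (1,2-dichloroethane, 70 °C) cleaves the ester without epimerising C3, rejoining the route at 17 and bypassing 16.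

**Further compounds**

F1 | step 3 | (2R,3R)-3-hydroxy-2-methylbutanoic acid | C[C@@H](O)[C@@H](C)C(=O)O
F2 | step 3 | (3R,4R)-3,4-dimethyloxetan-2-one | C[C@H]1OC(=O)[C@@H]1C
F3 | step 4 | (2S,3R)-6-allyl-5-hydroxy-2,3-dimethyl-2,3-dihydro-4H,8H-pyrano[2,3-f]chromene-4,8-dione | C=CCc1c(O)c2c(c3c1OC(=O)C=C3)O[C@@H](C)[C@@H](C)C2=O
F4 | step 4 | (2S,3R,10R)-6-allyl-5-hydroxy-2,3-dimethyl-10-phenyl-2,3,9,10-tetrahydro-4H,8H-pyrano[2,3-f]chromene-4,8-dione | C=CCc1c(O)c2c(c3c1OC(=O)C[C@@H]3c1ccccc1)O[C@@H](C)[C@@H](C)C2=O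
F5 | step 6 | (2S,3R,10R)-5-hydroxy-2,3-dimethyl-6-(3-methylbut-2-en-1-yl)-10-phenyl-2,3,9,10-tetrahydro-4H,8H-pyrano[2,3-f]chromene-4,8-dione | CC(C)=CCc1c(O)c2c(c3c1OC(=O)C[C@@H]3c1ccccc1)O[C@@H](C)[C@@H](C)C2=O
F6 | step 6 | methyl (3R)-3-[(2S,3R)-5-hydroxy-7-methoxy-2,3-dimethyl-6-(3-methylbut-2-en-1-yl)-4-oxochroman-8-yl]-3-phenylpropanoate | COc1c(CC=C(C)C)c(O)c2c(c1[C@H](CC(=O)OC)c1ccccc1)O[C@@H](C)[C@@H](C)C2=O
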